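**Retrosynthetic overview**
- 26-Hexacosanolide is one 27-membered ring (C1 carbonyl to C26, closed by the ester oxygen) with no stereocentre. The single strategic disconnection is the unfunctionalised C21–C22 bond, which lies twenty CH2 groups from C1 and five carbons from the ring oxygen.
- Raising C21 and C22 by one oxidation level (a carboxyl group on each) opens the ring to an acyclic diacid in which the C1(=O)–O ester acts as tether. Its bis(N-acyloxyphthalimide) should close to the lactone by nickel-electrocatalytic doubly decarboxylative C(sp3)–C(sp3) coupling, both activating groups leaving as CO2 and phthalimide in the same operation.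
- Enabling feature: C21 and C22 are plain primary ring methylenes flanked only by CH2. C1–C21 plus one carboxyl carbon is docosanedioic acid, C22–C26 plus one carboxyl carbon is a 6-oxyhexanoate, and the 27-membered ring is strain-free.
- The diacid comes from O-alkylation of docosanedioic acid with tert-butyl 6-bromohexanoate (forms O–C26), followed by tert-butyl cleavage.
- Ring order: the macrolactone is the only ring and is formed last.

Key step: step 4

Remark: the target has no stereocentre; ring atoms are numbered C1 (lactone carbonyl) to C26 (OCH2), and these numbers are used for the corresponding atoms of all precursors.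

**Step 1**
Reactants: 1 docosanedioic acid (threefold excess, surplus recovered); 2 tert-butyl 6-bromohexanoate
Product: 3 22-[(6-tert-butoxy-6-oxohexyl)oxy]-22-oxodocosanoic acid
Conditions: KHCO3 (1 equiv relative to 2), DMF, 70 °C
Reagents that add atoms: tert-butyl 6-bromohexanoate (2), BrCCCCCC(=O)OC(C)(C)C
Why: Carboxylate O-alkylation (SN2) of the half-potassium salt of 1 by the primary bromide forms the O–C26 bond, the excess of diacid should keep double alkylation low, and the tert-butyl ester is inert to carboxylate and bicarbonate.

**Step 2**
Reactants: 3 22-[(6-tert-butoxy-6-oxohexyl)oxy]-22-oxodocosanoic acid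
Product: 4 22-[(5-carboxypentyl)oxy]-22-oxodocosanoic acid
Conditions: CF3CO2H, CH2Cl2, rt
Reagents that add atoms: none
Why: Acidolysis of the tert-butyl ester (loss of 2-methylpropene via the tert-butyl cation) should free the second carboxyl group, while the primary alkyl ester, which cannot ionise in this way, stays intact.

**Step 3**
Reactants: 4 22-[(5-carboxypentyl)oxy]-22-oxodocosanoic acid; 5 N-hydroxyphthalimide
Product: 6 1,3-dioxoisoindolin-2-yl 22-({6-[(1,3-dioxoisoindolin-2-yl)oxy]-6-oxohexyl}oxy)-22-oxodocosanoate (bis redox-active ester)
Conditions: N,N'-diisopropylcarbodiimide (2.4 equiv), DMAP (cat.), CH2Cl2–THF, rt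
Reagents that add atoms: N-hydroxyphthalimide (5), ON1C(=O)c2ccccc2C1=O
Why: Steglich-type carbodiimide esterification of both carboxyl groups with N-hydroxyphthalimide should give the bis(N-acyloxyphthalimide) without touching the internal alkyl ester, and the product is purified by rapid filtration and crystallisation.

**Step 4**
Reactants: 6 bis redox-active ester
Product: 7 26-hexacosanolide (oxacycloheptacosan-2-one)
Conditions: NiCl2·6H2O (30 mol %), 2,2':6',2''-terpyridine (30 mol %), AgNO3 (0.3 equiv), LiCl, Mg anode / reticulated vitreous carbon cathode, undivided cell, constant current, NMP–THF, rt, 6 added by syringe pump (final about 2 mM)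
Reagents that add atoms: none
Why: Proposed new method: cathodically reduced nickel–terpyridine (monovalent or zerovalent nickel) and the silver-coated cathode should transfer single electrons to the two N-acyloxyphthalimide termini of 6, each of which fragments to phthalimide anion, CO2 and a primary alkyl radical (at C21 and at C22); the first radical is held as a persistent alkylnickel species until the second, formed on the same chain, is captured, and the resulting dialkyl trivalent nickel centre reductively eliminates to form C21–C22. The closest known reaction type is the intermolecular nickel-electrocatalytic doubly decarboxylative C(sp3)–C(sp3) coupling of two redox-active esters, which joins unhindered primary alkyl partners and tolerates carboxylic esters, so that only the intramolecular, macrocyclising use is new. The single ring, the 27-membered lactone, closes end to end by reductive elimination from a dialkylnickel intermediate that spans the chain (a macrocyclisation with no endo or exo alternative), and no stereocentre is created. The step needs ring closure to outrun oligomerisation, and coupling to outrun reduction or β-hydride loss at the alkylnickel chain ends. This should be secured by pseudo-high dilution, by both termini being the same unhindered primary class so that any intramolecular pairing gives the one product, by the strain-free polymethylene chain with the pre-formed C1(=O)–O ester as the only tether, and by the longer lifetime of an alkylnickel species compared with a free radical pair.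

**Compound list**
1 | docosanedioic acid | OC(=O)CCCCCCCCCCCCCCCCCCCCC(=O)O | starting material
2 | tert-butyl 6-bromohexanoate | BrCCCCCC(=O)OC(C)(C)C | starting material
3 | 22-[(6-tert-butoxy-6-oxohexyl)oxy]-22-oxodocosanoic acid | OC(=O)CCCCCCCCCCCCCCCCCCCCC(=O)OCCCCCC(=O)OC(C)(C)C | intermediate
4 | 22-[(5-carboxypentyl)oxy]-22-oxodocosanoic acid | OC(=O)CCCCCCCCCCCCCCCCCCCCC(=O)OCCCCCC(=O)O | intermediate
5 | N-hydroxyphthalimide | ON1C(=O)c2ccccc2C1=O | starting material
6 | 1,3-dioxoisoindolin-2-yl 22-({6-[(1,3-dioxoisoindolin-2-yl)oxy]-6-oxohexyl}oxy)-22-oxodocosanoate | O=C1c2ccccc2C(=O)N1OC(=O)CCCCCCCCCCCCCCCCCCCCC(=O)OCCCCCC(=O)ON1C(=O)c2ccccc2C1=O | intermediate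
7 | 26-hexacosanolide (oxacycloheptacosan-2-one) | O=C1CCCCCCCCCCCCCCCCCCCCCCCCCO1 | target

**Total step count:** 4
**Longest linear sequence:** 4 steps (1 → 3 → 4 → 6 → 7)

**Steps most likely to fail**

1. Step 4 (proposed new method). Intermolecular coupling may outcompete ring closure and give oligomeric esters, and the alkylnickel chain ends may be reduced or lose a β-hydride before the second end is engaged, giving open-chain products. The fallback uses known chemistry, sets out from 1 and comes back to the route at 7.
   - Compound 1 would be half-esterified (MeOH, cat. H2SO4, toluene, reflux; mono-ester separated from diacid and diester) to 22-methoxy-22-oxodocosanoic acid F1.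
   - Crossed Kolbe electrolysis of F1 with an excess of commercial 6-bromohexanoic acid (Pt electrodes, MeOH, NaOMe for partial neutralisation, 45 °C, high current density) should give methyl 26-bromohexacosanoate F2. The C21–C22 bond is then made by the classical intermolecular anodic decarboxylative coupling on open chains.
   - Acid hydrolysis (aq. HBr, AcOH, reflux) would give 26-bromohexacosanoic acid F3.
   - The ring would then be closed at O–C26 by intramolecular carboxylate alkylation (Cs2CO3, DMF, high dilution, 80 °C), a known macrolactonisation of ω-halo acids, to reach 7.

2. Step 1. Double O-alkylation of the diacid and poor solubility of its half-salt may leave little of the mono-ester. The fallback sets out from 1 and comes back to the route at 4.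
   - Compound 1 would first be mono-protected with N,N-dimethylformamide di-tert-butyl acetal (toluene, 80 °C; the mono-ester separated from diacid and diester) to give 22-tert-butoxy-22-oxodocosanoic acid F4.
   - Its single carboxyl group would be alkylated with 2 (KHCO3, DMF, 70 °C), where over-alkylation is structurally impossible, to give tert-butyl 6-[(22-tert-butoxy-22-oxodocosanoyl)oxy]hexanoate F5.
   - Both tert-butyl esters of F5 would be cleaved under the conditions of step 2 (CF3CO2H, CH2Cl2, rt) to give 4.

3. Step 3. Activation of both carboxyl groups may stay incomplete through O-to-N acyl shift to N-acylureas, and the activated esters may hydrolyse during purification. The fallback sets out from 4 and comes back to the route at 6.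
   - Compound 4 would be converted with oxalyl chloride (cat. DMF, CH2Cl2, rt) into 6-chloro-6-oxohexyl 22-chloro-22-oxodocosanoate F6.
   - F6 would be acylated onto N-hydroxyphthalimide 5 (Et3N, CH2Cl2, 0 °C) to give 6, isolated by crystallisation without chromatography.

**Further compounds**
F1 | step 4 | 22-methoxy-22-oxodocosanoic acid | COC(=O)CCCCCCCCCCCCCCCCCCCCC(=O)O
F2 | step 4 | methyl 26-bromohexacosanoate | COC(=O)CCCCCCCCCCCCCCCCCCCCCCCCCBr
F3 | step 4 | 26-bromohexacosanoic acid | OC(=O)CCCCCCCCCCCCCCCCCCCCCCCCCBr
F4 | step 1 | 22-tert-butoxy-22-oxodocosanoic acid | CC(C)(C)OC(=O)CCCCCCCCCCCCCCCCCCCCC(=O)O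
F5 | step 1 | tert-butyl 6-[(22-tert-butoxy-22-oxodocosanoyl)oxy]hexanoate | CC(C)(C)OC(=O)CCCCCCCCCCCCCCCCCCCCC(=O)OCCCCCC(=O)OC(C)(C)C
F6 | step 3 | 6-chloro-6-oxohexyl 22-chloro-22-oxodocosanoate | ClC(=O)CCCCCCCCCCCCCCCCCCCCC(=O)OCCCCCC(=O)Cl
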